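Each unit of reagent stays reagent in the second phase, reagent in the reaction phase or reagent bound in target, so these three fractions of its charge add up to one at each moment.

    reagent in the reaction phase ⇌ reagent in the second phase, rate k1*([reagent in the reaction phase] - [reagent in the second phase]/K1) per volume of the first phase (K1 = 1.59, k1 = 0.124 min⁻¹)
    substrate + reagent in the reaction phase ⇌ target (K2 = 2.0 M⁻¹, k2 = 1.07 M⁻¹ min⁻¹)
    2 substrate → self-condensation product (k3 = 1.45 × 10⁻⁴ M⁻¹ min⁻¹)

substrate 0.25 M; reagent in the second phase 0.250 M; time 4.0 h; volume of the second phase over the first 1.0

- percentages count the substrate that a species holds: one self-condensation product counts as two
- two of one species on the left: rate k times its square, two consumed each time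
- in the second phase: reagent in the second phase; everything else is in the first
- charges count per volume of the first phase; a concentration in a rate is the amount of a species over the volume of its own phase; every rate counts per litre of the first phase
- run time (flask): 4.0 h

* how much target there is at 4.0 h, in percent of the substrate charged
* the change that raises the amount of target at 4.0 h, in percent of the substrate charged most ("none" if none brings more than 2 percentage points) (red / ochre / none)
* amount of target at 4.0 h, in percent of the substrate charged, after ochre

- red: doubling the amount of reagent in the second phase, all else as stated
- ochre: doubling the transfer coefficient of step 1, all else as stated

I follow one unit of reagent. At rest, its reaction-phase place has weight one and its second-phase place weight 1.59. Together they make 2.59, the free weight of the reagent. Target has weight 2.0 M⁻¹ times the free substrate, and the chance of sitting in target is that weight over itself plus the free weight. I may use rest because the transfer relaxes in about 4.95 min and the addition takes about 3.74 min, both far shorter than the 4.0 h. Self-condensation has a first half-life of 230 h, far longer than the run.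

The two charges are equal, so this chance is also the target as a fraction of the substrate charged. In one extreme flask, substrate is never drawn down, and the chance is 16.2%. In the other, substrate has already lost that whole fraction, and the chance is 13.9%. The real flask lies between them, and one more pass gives 14.2%, the figure I commit to. Ochre changes the transfer coefficient, which stands nowhere in the free weight, so target should stay put. Red doubles the reagent and draws substrate lower, and one pass puts target near 24.3%. Watch for target going flat early: this is thermodynamic control.

The forecast gives 14.05%, less than my 14.2%, with 14.05% after ochre and red as best, holding that ochre “only speeds an already equilibrated transfer”. The flask gives 14.1%, 14.1% after ochre, and red as best, with a gain of 11 percentage points. In this flask at 4.00 h, the addition relaxes, both ways together, with a half-life of 0.815 min, short against the 4.0 h, and target already reads 13.9% at 0.400 h. With substrate read at 84.7%, the free weight gives this flask a chance of 14.0%. The neighbour flask, with 1.0 M of substrate, keeps 85% of it, so the same weight gives 9.89% of its substrate as target, and that flask reads 9.90%.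

The numbers of this flask are made up; the flask was simulated.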